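## Retrosynthetic overview

1. The target comes from its hexa-O-alkyl ether by a global ether cleavage in the last step. C2 is the only stereocentre. It is bought in (2S)-naringenin and carried through without strong base.
2. Flavone ring C is disconnected to an o-iodophenol, CO and 4-ethynylanisole (carbonylative Sonogashira coupling, then 6-endo oxa-Michael closure).
3. Flavone ring A, and with it the tetra-ortho-substituted C6–C8'' bond, is built on naringenin C6 by a pericyclic cascade. An aryl ketene takes up two ethoxyacetylenes: [2+2], 4π opening, [2+2], 4π opening, 6π electrocyclization.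
4. The aryl ketene comes from retro-ene cleavage of a tert-butyl ynol ether. That ether comes from Negishi coupling of tri-O-benzyl-6-iodonaringenin.
5. Ring order: naringenin rings A, B, C and flavone ring B are bought. Flavone ring A is formed first and flavone ring C second.

Assumption: the SMILES defines only C2 (S), so the sense of the hindered 6,8''-biaryl axis is left open and atropisomers are not separated; commercial (2S)-naringenin is taken as enantiopure, with ee checked on receipt.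

## Route

Step 1
Reactants: 1 (2S)-naringenin; 2 N-iodosuccinimide
Product: 3 (2S)-6-iodonaringenin
Conditions: NIS (1.0 equiv), DMF, 20 °C, dark, 3 h
Reagents that add atoms: N-iodosuccinimide O=C1CCC(=O)N1I
Why: Neutral electrophilic aromatic iodination goes to C6, the carbon flanked by the two free hydroxyls of the acylphloroglucinol ring, and with no base present C2 is untouched.

Step 2
Reactants: 3 (2S)-6-iodonaringenin; 4 benzyl alcohol
Product: 5 (2S)-5,7-bis(benzyloxy)-2-[4-(benzyloxy)phenyl]-6-iodochroman-4-one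
Conditions: BnOH (3.6 equiv), PPh3 (3.9 equiv), DIAD (3.9 equiv), THF, 0 °C to 20 °C
Reagents that add atoms: benzyl alcohol OCc1ccccc1
Why: Threefold Mitsunobu etherification alkylates even the chelated 5-OH under near-neutral conditions, which avoids the base-induced retro-oxa-Michael ring opening that would racemise C2.

Step 3
Reactants: 6 potassium tert-butoxide; 7 trichloroethylene
Product: 10 (E)-tert-butyl 1,2-dichlorovinyl ether, via dichloroacetylene 8 (not isolated), via tert-butanol 9 (not isolated)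
Conditions: KOtBu (1.0 equiv), THF, −78 °C to 20 °C
Reagents that add atoms: potassium tert-butoxide CC(C)(C)[O-].[K+]; trichloroethylene ClC=C(Cl)Cl
Why: Dehydrochlorination gives dichloroacetylene, and alkoxide-catalysed anti addition of tert-butanol to it gives the (E)-dichlorovinyl ether (elimination–addition route to dichloroenol ethers).

Step 4
Reactants: 5 tri-O-benzyl-6-iodonaringenin; 10 (E)-tert-butyl 1,2-dichlorovinyl ether
Product: 14 (2S)-5,7-bis(benzyloxy)-2-[4-(benzyloxy)phenyl]-6-(tert-butoxyethynyl)chroman-4-one, via tert-butoxychloroacetylene 11 (not isolated), via lithium tert-butoxyacetylide 12 (not isolated), via (tert-butoxyethynyl)zinc chloride 13 (not isolated)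
Conditions: 10 (1.5 equiv), n-BuLi (3.1 equiv), THF, −78 to −40 °C; ZnCl2 (1.7 equiv), to 0 °C; then 5, Pd(PPh3)4 (5 mol %), 25–40 °C; Et3N-washed silica
Reagents that add atoms: (E)-tert-butyl 1,2-dichlorovinyl ether CC(C)(C)O/C(Cl)=C\Cl
Why: Elimination and chlorine–lithium exchange unmask the alkoxyacetylide, and after transmetalation the slim, non-basic alkynylzinc undergoes Negishi coupling with the di-ortho-substituted iodide below 40 °C, which spares both the ketone and C2.

Step 5
Reactants: 14 tert-butyl ynol ether; 15 ethoxyacetylene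
Product: 22 (2S)-5,7-bis(benzyloxy)-2-[4-(benzyloxy)phenyl]-6-(2,4-diethoxy-6-hydroxyphenyl)chroman-4-one, via aryl ketene 16 (not isolated), via 4-aryl-3-ethoxycyclobutenone 17 (not isolated), via aryl vinylketene 18 (not isolated), via 4-vinylcyclobutenone adduct 19 (not isolated), via dienylketene 20 (not isolated), via cyclohexa-2,4-dienone tautomer 21 (not isolated)
Conditions: 15 (10 equiv), toluene (0.02 M in 14), sealed tube, 90 °C, 6 h, then 105 °C, 12 h
Reagents that add atoms: ethoxyacetylene CCOC#C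
Why: Retro-ene loss of isobutene unmasks aryl ketene 16, which runs a Danheiser-type benzannulation cascade ([2+2] at the nucleophilic CH of 15, 4π electrocyclic opening, second [2+2], 4π opening, 6π electrocyclization, tautomerization) that builds flavone ring A directly on C6 with the ketene oxygen as its only free OH; the blocked ortho positions of the aryl group stop naphthol-type closure, no new stereocentre survives, and the neutral medium leaves C2 alone.

Step 6
Reactants: 22 biaryl phenol; 2 N-iodosuccinimide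
Product: 23 (2S)-5,7-bis(benzyloxy)-2-[4-(benzyloxy)phenyl]-6-(4,6-diethoxy-2-hydroxy-3-iodophenyl)chroman-4-one
Conditions: NIS (1.0 equiv), MeCN–CH2Cl2, −20 to 0 °C
Reagents that add atoms: N-iodosuccinimide O=C1CCC(=O)N1I
Why: Electrophilic aromatic iodination picks the free-phenol ring over the carbonyl-deactivated naringenin ring, and within it the less crowded carbon between OH and OEt rather than the one between two OEt groups.

Step 7
Reactants: 23 o-iodophenol; 24 4-ethynylanisole; 25 carbon monoxide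
Product: 27 (2S)-5,7-bis(benzyloxy)-2-[4-(benzyloxy)phenyl]-6-[5,7-diethoxy-2-(4-methoxyphenyl)-4-oxo-4H-chromen-8-yl]chroman-4-one, via o-hydroxyaryl ynone 26 (not isolated)
Conditions: PdCl2(PPh3)2 (5 mol %), CO (1 atm), Et3N (3 equiv), THF–H2O, 25–40 °C; then DMAP (20 mol %), 40 °C
Reagents that add atoms: 4-ethynylanisole C#Cc1ccc(OC)cc1; carbon monoxide [C-]#[O+]
Why: Copper-free carbonylative Sonogashira coupling gives ynone 26, whose single ortho OH closes flavone ring C by DMAP-catalysed 6-endo oxa-Michael addition, so only the 8''-linked flavone can form and the weak amine bases at or below 40 °C do not enolise the flavanone.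

Step 8
Reactants: 27 hexa-O-alkyl biflavonoid
Product: 28 (2S)-6-[5,7-dihydroxy-2-(4-hydroxyphenyl)-4-oxo-4H-chromen-8-yl]-5,7-dihydroxy-2-(4-hydroxyphenyl)chroman-4-one (target)
Conditions: BCl3 (12 equiv), n-Bu4NI (9 equiv), CH2Cl2, −78 to 0 °C; ice water; MeOH co-evaporation
Reagents that add atoms: none
Why: Boron-activated SN2 ether cleavage by iodide removes the benzyl, ethyl and methyl groups at their primary carbons, while O1 of the flavanone is a weakly basic vinylogous-ester oxygen next to the boron-chelated C4=O/O5 unit and keeps the C2–O bond and the S configuration intact at or below 0 °C.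

## Compound list

1 | (2S)-naringenin | O=C1C[C@@H](c2ccc(O)cc2)Oc2cc(O)cc(O)c21 | starting material
2 | N-iodosuccinimide | O=C1CCC(=O)N1I | starting material
3 | (2S)-6-iodonaringenin | O=C1C[C@@H](c2ccc(O)cc2)Oc2cc(O)c(I)c(O)c21 | intermediate
4 | benzyl alcohol | OCc1ccccc1 | starting material
5 | (2S)-5,7-bis(benzyloxy)-2-[4-(benzyloxy)phenyl]-6-iodochroman-4-one | O=C1C[C@@H](c2ccc(OCc3ccccc3)cc2)Oc2cc(OCc3ccccc3)c(I)c(OCc3ccccc3)c21 | intermediate
6 | potassium tert-butoxide | CC(C)(C)[O-].[K+] | starting material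
7 | trichloroethylene | ClC=C(Cl)Cl | starting material
8 | dichloroacetylene | ClC#CCl | intermediate
9 | tert-butanol | CC(C)(C)O | intermediate
10 | (E)-tert-butyl 1,2-dichlorovinyl ether | CC(C)(C)O/C(Cl)=C\Cl | intermediate
11 | tert-butoxychloroacetylene | CC(C)(C)OC#CCl | intermediate
12 | lithium tert-butoxyacetylide | CC(C)(C)OC#C[Li] | intermediate
13 | (tert-butoxyethynyl)zinc chloride | CC(C)(C)OC#C[Zn]Cl | intermediate
14 | (2S)-5,7-bis(benzyloxy)-2-[4-(benzyloxy)phenyl]-6-(tert-butoxyethynyl)chroman-4-one | O=C1C[C@@H](c2ccc(OCc3ccccc3)cc2)Oc2cc(OCc3ccccc3)c(C#COC(C)(C)C)c(OCc3ccccc3)c21 | intermediate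
15 | ethoxyacetylene | CCOC#C | starting material
16 | aryl ketene, 2-[(2S)-tri-O-benzylnaringenin-6-yl]ethen-1-one | O=C1C[C@@H](c2ccc(OCc3ccccc3)cc2)Oc2cc(OCc3ccccc3)c(C=C=O)c(OCc3ccccc3)c21 | intermediate
17 | 4-aryl-3-ethoxycyclobut-2-en-1-one (ring CH epimers) | O=C1C[C@@H](c2ccc(OCc3ccccc3)cc2)Oc2cc(OCc3ccccc3)c(C4C(=O)C=C4OCC)c(OCc3ccccc3)c21 | intermediate
18 | aryl vinylketene, 4-aryl-3-ethoxybuta-1,3-dien-1-one | O=C1C[C@@H](c2ccc(OCc3ccccc3)cc2)Oc2cc(OCc3ccccc3)c(C=C(OCC)C=C=O)c(OCc3ccccc3)c21 | intermediate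
19 | 3-ethoxy-4-(2-aryl-1-ethoxyvinyl)cyclobut-2-en-1-one | O=C1C[C@@H](c2ccc(OCc3ccccc3)cc2)Oc2cc(OCc3ccccc3)c(C=C(OCC)C4C(=O)C=C4OCC)c(OCc3ccccc3)c21 | intermediate
20 | dienylketene, 6-aryl-3,5-diethoxyhexa-1,3,5-trien-1-one | O=C1C[C@@H](c2ccc(OCc3ccccc3)cc2)Oc2cc(OCc3ccccc3)c(C=C(OCC)C=C(OCC)C=C=O)c(OCc3ccccc3)c21 | intermediate
21 | 6-aryl-3,5-diethoxycyclohexa-2,4-dien-1-one | O=C1C[C@@H](c2ccc(OCc3ccccc3)cc2)Oc2cc(OCc3ccccc3)c(C4C(=O)C=C(OCC)C=C4OCC)c(OCc3ccccc3)c21 | intermediate
22 | (2S)-5,7-bis(benzyloxy)-2-[4-(benzyloxy)phenyl]-6-(2,4-diethoxy-6-hydroxyphenyl)chroman-4-one | O=C1C[C@@H](c2ccc(OCc3ccccc3)cc2)Oc2cc(OCc3ccccc3)c(-c4c(O)cc(OCC)cc4OCC)c(OCc3ccccc3)c21 | intermediate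
23 | (2S)-5,7-bis(benzyloxy)-2-[4-(benzyloxy)phenyl]-6-(4,6-diethoxy-2-hydroxy-3-iodophenyl)chroman-4-one | O=C1C[C@@H](c2ccc(OCc3ccccc3)cc2)Oc2cc(OCc3ccccc3)c(-c4c(O)c(I)c(OCC)cc4OCC)c(OCc3ccccc3)c21 | intermediate
24 | 4-ethynylanisole | C#Cc1ccc(OC)cc1 | starting material
25 | carbon monoxide | [C-]#[O+] | starting material
26 | (2S)-5,7-bis(benzyloxy)-2-[4-(benzyloxy)phenyl]-6-{4,6-diethoxy-2-hydroxy-3-[3-(4-methoxyphenyl)propioloyl]phenyl}chroman-4-one | O=C1C[C@@H](c2ccc(OCc3ccccc3)cc2)Oc2cc(OCc3ccccc3)c(-c4c(O)c(C(=O)C#Cc5ccc(OC)cc5)c(OCC)cc4OCC)c(OCc3ccccc3)c21 | intermediate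
27 | (2S)-5,7-bis(benzyloxy)-2-[4-(benzyloxy)phenyl]-6-[5,7-diethoxy-2-(4-methoxyphenyl)-4-oxo-4H-chromen-8-yl]chroman-4-one | O=C1C[C@@H](c2ccc(OCc3ccccc3)cc2)Oc2cc(OCc3ccccc3)c(-c4c(OCC)cc(OCC)c5c(=O)cc(-c6ccc(OC)cc6)oc45)c(OCc3ccccc3)c21 | intermediate
28 | (2S)-naringenin-(6→8'')-apigenin | O=C1C[C@@H](c2ccc(O)cc2)Oc2cc(O)c(-c3c(O)cc(O)c4c(=O)cc(-c5ccc(O)cc5)oc34)c(O)c21 | target

## Step count and risks

Total steps: 8. Longest linear sequence: 7 (steps 1, 2, 4, 5, 6, 7, 8). Step 3 is a one-step side branch.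

**Most at risk: step 5.**
- Free aryl ketene 16 can be caught by its own ortho benzyloxy oxygens or by unreacted 14.
- Phenol 22 can be acylated by the ketenes or can add to the excess of 15.

The fallback keeps the benzannulation but never forms a free aryl ketene. It sets out from 5 and comes back at 22. Compound 15 is metalated (n-BuLi, then ZnCl2) to (ethoxyethynyl)zinc chloride F1. F1 is coupled with 5 under Pd(PPh3)4 to the thermally sturdier (2S)-5,7-bis(benzyloxy)-2-[4-(benzyloxy)phenyl]-6-(ethoxyethynyl)chroman-4-one F2. Separately, acetyl chloride and Et3N give ketene F3, which adds to 15 by [2+2] to give 3-ethoxycyclobut-2-en-1-one F4. Heating F2 with 1.3 equiv of F4 in toluene at 110–120 °C opens F4 to its vinylketene. That ketene adds to the aryl-bearing alkyne carbon of F2, and 4π opening and 6π closure then deliver the same phenol 22.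

**Second: step 7.**
- The iodide is flanked by OH and OEt.
- Direct Sonogashira coupling would lead to a benzofuran.
- 5-exo closure would lead to an aurone.

The fallback brings in C2''–C4'' as an isoxazole, a masked 1,3-diketone, instead of CO plus alkyne. It sets out from 23 and comes back at 27. 4-Methoxybenzaldoxime and PhI(OAc)2 give 4-methoxybenzonitrile oxide F5. F5 adds to ethynyltributylstannane in a 1,3-dipolar cycloaddition to give 3-(4-methoxyphenyl)-5-(tributylstannyl)isoxazole F6. Stille coupling of F6 with 23 (Pd2(dba)3, AsPh3, CuI, DMF, 50 °C) gives the 5-(2-hydroxyaryl)isoxazole F7. Mo(CO)6 in MeCN–H2O at 80 °C cleaves the N–O bond of F7 to the (Z)-β-aminoenone F8. Dilute HCl in AcOH at 20 °C closes F8 to 27 with loss of ammonia. No step in this sequence uses base.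

**Third: step 8.** The unactivated 7''-OEt and 4'''-OMe groups may need more time or warmth than the benzylic C2–O1 bond tolerates, which would erode the ee. The fallback replaces the primary ethers with groups that iodide-free BCl3 removes between −78 and −20 °C. It sets out from 14 and comes back only at 28.
1. Isopropanol, KH and 7 give (E)-isopropyl 1,2-dichlorovinyl ether F9.
2. n-BuLi (2 equiv) followed by water turns F9 into isopropoxyacetylene F10.
3. The cascade of step 5, run with F10 in large excess at 85–90 °C, gives the 2,4-diisopropoxy-6-hydroxyphenyl compound F11.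
4. NIS converts F11 to the iodophenol F12.
5. Carbonylative annulation of F12 with commercial 1-(benzyloxy)-4-ethynylbenzene gives the tetrabenzyl diisopropyl ether F13.
6. BCl3 alone then strips the secondary and benzylic ethers of F13 to give 28.

## Further compounds

F1 | step 5 | (ethoxyethynyl)zinc chloride | CCOC#C[Zn]Cl
F2 | step 5 | (2S)-5,7-bis(benzyloxy)-2-[4-(benzyloxy)phenyl]-6-(ethoxyethynyl)chroman-4-one | O=C1C[C@@H](c2ccc(OCc3ccccc3)cc2)Oc2cc(OCc3ccccc3)c(C#COCC)c(OCc3ccccc3)c21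
F3 | step 5 | ketene | C=C=O
F4 | step 5 | 3-ethoxycyclobut-2-en-1-one | CCOC1=CC(=O)C1
F5 | step 7 | 4-methoxybenzonitrile oxide | COc1ccc(cc1)C#[N+][O-]
F6 | step 7 | 3-(4-methoxyphenyl)-5-(tributylstannyl)isoxazole | CCCC[Sn](CCCC)(CCCC)c1cc(-c2ccc(OC)cc2)no1
F7 | step 7 | (2S)-5,7-bis(benzyloxy)-2-[4-(benzyloxy)phenyl]-6-{4,6-diethoxy-2-hydroxy-3-[3-(4-methoxyphenyl)isoxazol-5-yl]phenyl}chroman-4-one | O=C1C[C@@H](c2ccc(OCc3ccccc3)cc2)Oc2cc(OCc3ccccc3)c(-c4c(O)c(-c5cc(-c6ccc(OC)cc6)no5)c(OCC)cc4OCC)c(OCc3ccccc3)c21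
F8 | step 7 | (2S)-6-{3-[(Z)-3-amino-3-(4-methoxyphenyl)acryloyl]-4,6-diethoxy-2-hydroxyphenyl}-5,7-bis(benzyloxy)-2-[4-(benzyloxy)phenyl]chroman-4-one | O=C1C[C@@H](c2ccc(OCc3ccccc3)cc2)Oc2cc(OCc3ccccc3)c(-c4c(O)c(C(=O)/C=C(\N)c5ccc(OC)cc5)c(OCC)cc4OCC)c(OCc3ccccc3)c21
F9 | step 8 | (E)-isopropyl 1,2-dichlorovinyl ether | CC(C)O/C(Cl)=C\Cl
F10 | step 8 | isopropoxyacetylene | CC(C)OC#C
F11 | step 8 | (2S)-5,7-bis(benzyloxy)-2-[4-(benzyloxy)phenyl]-6-(2-hydroxy-4,6-diisopropoxyphenyl)chroman-4-one | O=C1C[C@@H](c2ccc(OCc3ccccc3)cc2)Oc2cc(OCc3ccccc3)c(-c4c(O)cc(OC(C)C)cc4OC(C)C)c(OCc3ccccc3)c21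
F12 | step 8 | (2S)-5,7-bis(benzyloxy)-2-[4-(benzyloxy)phenyl]-6-(2-hydroxy-3-iodo-4,6-diisopropoxyphenyl)chroman-4-one | O=C1C[C@@H](c2ccc(OCc3ccccc3)cc2)Oc2cc(OCc3ccccc3)c(-c4c(O)c(I)c(OC(C)C)cc4OC(C)C)c(OCc3ccccc3)c21
F13 | step 8 | (2S)-5,7-bis(benzyloxy)-2-[4-(benzyloxy)phenyl]-6-{2-[4-(benzyloxy)phenyl]-5,7-diisopropoxy-4-oxo-4H-chromen-8-yl}chroman-4-one | O=C1C[C@@H](c2ccc(OCc3ccccc3)cc2)Oc2cc(OCc3ccccc3)c(-c4c(OC(C)C)cc(OC(C)C)c5c(=O)cc(-c6ccc(OCc7ccccc7)cc6)oc45)c(OCc3ccccc3)c21
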